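**Plan**
1. Retrosynthesis: ring B is opened at C6=C7 (intramolecular Knoevenagel) and at C5–C6 (malonate chain extension of a C4a carboxylic acid); two hydrogens are removed from C4/C4a to reach a cyclohexa-1,3-diene; ring A is then cut at C2=C3 and C4a–C8a.
2. Enabling feature: in ring A (C1, C2, C3, C4, C4a, C8a) C2 is a former ketone carbon next to the ester-bearing C1, a β-keto ester whose alkylidene carbon is C8a. C3–C4–C4a is an allyl unit carrying H, CO2Me and the C5 carboxyl, which is an allylic phosphorus ylide. One Michael/Wittig event therefore makes C4a–C8a and C2=C3.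
3. Forward: methyl 3-oxononadecanoate supplies both C16 arms (as keto ester and as ketal aldehyde, joined by Knoevenagel); the ylide is made from methyl pyruvate; ring A closes in step 9, ring B last in step 13.
4. Stereochemistry: C8a comes from the catalyst in the Michael stage and C1 settles trans to it by allylic strain. C4 and C4a come from conjugate reduction on the face opposite the C8a side chain, and the cis ring fusion is carried through the ring B closure.

Key step: step 9

Remark: the enantiomer of the thiourea that delivers (5S,6S)-15 in step 9 is fixed in a first screen, and the route is written for it.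

Step 1
Reactants: 1 methyl acetoacetate; 2 1-bromopentadecane
Product: 4 methyl 3-oxononadecanoate, via acetoacetate dianion 3 (not isolated)
Conditions: NaH, THF, 0 °C; n-BuLi, 0 °C; then 2, 0 °C to rt; 1 M HCl
Reagents that add atoms: none
Why: γ-Alkylation of the acetoacetate dianion, in which the more basic terminal carbanion is alkylated by the primary bromide, puts the C16 chain on the ketone carbon; no stereocentre is formed.

Step 2
Reactants: 4 methyl 3-oxononadecanoate
Product: 5 methyl 2-(2-hexadecyl-1,3-dioxolan-2-yl)acetate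
Conditions: HOCH2CH2OH, TsOH·H2O (cat.), toluene, reflux, Dean–Stark
Reagents that add atoms: ethylene glycol, OCCO
Why: Acid-catalysed ketalisation with azeotropic removal of water masks the ketone that will become C7, so that only one keto ester unit is present in the Knoevenagel and Michael steps.

Step 3
Reactants: 5 methyl 2-(2-hexadecyl-1,3-dioxolan-2-yl)acetate
Product: 6 2-(2-hexadecyl-1,3-dioxolan-2-yl)acetaldehyde
Conditions: i-Bu2AlH (1.05 equiv), CH2Cl2, −78 °C; MeOH, then aqueous Rochelle salt
Reagents that add atoms: none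
Why: Partial reduction of the ester by i-Bu2AlH at −78 °C should stop at the aluminium hemiacetal, stabilised by chelation to a dioxolane oxygen, and give the aldehyde on work-up.

Step 4
Reactants: 4 methyl 3-oxononadecanoate; 6 2-(2-hexadecyl-1,3-dioxolan-2-yl)acetaldehyde
Product: 7 methyl (2Z)-2-[2-(2-hexadecyl-1,3-dioxolan-2-yl)ethylidene]-3-oxononadecanoate
Conditions: piperidine (10 mol%), AcOH (10 mol%), CH2Cl2, 4 Å MS, 0 °C
Reagents that add atoms: none
Why: Knoevenagel condensation under piperidinium acetate, in which the iminium ion of 6 is attacked by the enol of 4 and loss of the amine gives the alkylidene β-keto ester, expected as an E/Z mixture from which the (Z) isomer is taken on and the other re-equilibrated under the same catalysis; low temperature and a small excess of 6 hold back a second, Michael addition of 4.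

Step 5
Reactants: 8 methyl pyruvate; 9 tert-butyl (triphenyl-λ5-phosphanylidene)acetate
Product: 10 4-tert-butyl 1-methyl (2E)-2-methylbut-2-enedioate
Conditions: CH2Cl2, rt
Reagents that add atoms: none
Why: Wittig olefination of the activated ketone of methyl pyruvate by the stabilised ylide; the alkene geometry (mainly E expected) is of no consequence because it is lost at the ylide stage of step 8.

Step 6
Reactants: 10 4-tert-butyl 1-methyl (2E)-2-methylbut-2-enedioate
Product: 11 4-tert-butyl 1-methyl (2Z)-2-(bromomethyl)but-2-enedioate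
Conditions: N-bromosuccinimide, AIBN (cat.), PhCF3, 85 °C
Reagents that add atoms: N-bromosuccinimide, O=C1CCC(=O)N1Br
Why: Wohl–Ziegler bromination, in which the methyl group carries the only allylic C–H bonds and the ester-conjugated allyl radical is brominated at that terminus, the tert-butyl ester being inert under neutral radical conditions.

Step 7
Reactants: 11 4-tert-butyl 1-methyl (2Z)-2-(bromomethyl)but-2-enedioate
Product: 12 [(2Z)-4-tert-butoxy-2-(methoxycarbonyl)-4-oxobut-2-en-1-yl]triphenylphosphonium bromide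
Conditions: PPh3, toluene, rt
Reagents that add atoms: triphenylphosphine, c1ccc(cc1)P(c1ccccc1)c1ccccc1
Why: SN2 quaternisation of triphenylphosphine by the primary allylic bromide, driven by precipitation of the salt.

Step 8
Reactants: 12 [(2Z)-4-tert-butoxy-2-(methoxycarbonyl)-4-oxobut-2-en-1-yl]triphenylphosphonium bromide
Product: 13 4-tert-butyl 1-methyl 2-[(triphenyl-λ5-phosphanylidene)methyl]but-2-enedioate
Conditions: 1 M NaOH (aq.), CH2Cl2, 0 °C; phases separated, dried, concentrated
Reagents that add atoms: none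
Why: Deprotonation of the CH2–P group, acidified by phosphorus and vinylogously by the tert-butyl ester, gives a stabilised allylic ylide that can be extracted free of salt and base for step 9.

Step 9
Reactants: 7 methyl (2Z)-2-[2-(2-hexadecyl-1,3-dioxolan-2-yl)ethylidene]-3-oxononadecanoate; 13 4-tert-butyl 1-methyl 2-[(triphenyl-λ5-phosphanylidene)methyl]but-2-enedioate
Product: 15 1-tert-butyl 2,5-dimethyl (5S,6S)-4-hexadecyl-6-[(2-hexadecyl-1,3-dioxolan-2-yl)methyl]cyclohexa-1,3-diene-1,2,5-tricarboxylate, via Michael-adduct ylide 14 (not isolated)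
Conditions: 1,1′-(trans-cyclohexane-1,2-diyl)bis{3-[3,5-bis(trifluoromethyl)phenyl]thiourea} (10 mol%, enantiomer giving the drawn configuration of 15), toluene, 4 Å MS, −30 °C; then 80 °C
Reagents that add atoms: none
Why: Proposed new method: the bis-thiourea binds the two carbonyl groups of alkylidene β-keto ester 7 through N–H···O bonds and shields one face of its β-carbon, the γ-carbon of the stabilised allylic ylide 13 adds there (Michael addition), the zwitterion passes its γ-proton to the β-keto ester enolate to give ylide 14, and on warming the ylide carbon attacks the C(=O)C16 ketone in an intramolecular Wittig reaction that expels Ph3PO. The closest known reaction types are the base-mediated tandem Michael/Wittig [3+3] annulation of crotonate-derived allylic phosphorus ylides with enones to cyclohexa-1,3-dienes and the thiourea-catalysed enantioselective addition of stabilised phosphorus ylides to nitroalkenes and N-acyl imines; their combination on an alkylidene β-keto ester is what is new. The one ring closed, the cyclohexadiene that becomes ring A, forms by 6-exo-trig attack of the ylide carbon on the ketone after the intermolecular C–C bond has been made. C6 (later C8a) is set in the Michael stage by the catalyst, and C5 (later C1) should settle trans to it during ring closure because both substituents then sit pseudoaxial and escape A(1,2) strain with the flanking CO2t-Bu and hexadecyl groups. The step needs γ- rather than α-attack of the ylide (the α-adduct cannot close a six-membered ring and reverts), olefination of the ketone and not of an ester, and no uncatalysed or Ph3PO-inhibited addition; the first two follow from ring size and carbonyl reactivity, the last from running the Michael stage cold so that Ph3PO appears only in the thermal stage.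

Step 10
Reactants: 15 1-tert-butyl 2,5-dimethyl (5S,6S)-4-hexadecyl-6-[(2-hexadecyl-1,3-dioxolan-2-yl)methyl]cyclohexa-1,3-diene-1,2,5-tricarboxylate
Product: 16 1-tert-butyl 2,5-dimethyl (1S,2R,5S,6R)-4-hexadecyl-6-[(2-hexadecyl-1,3-dioxolan-2-yl)methyl]cyclohex-3-ene-1,2,5-tricarboxylate
Conditions: Cu(OAc)2·H2O (5 mol%), 1,2-bis(diphenylphosphino)benzene (5 mol%), (EtO)2MeSiH, t-BuOH, toluene, 0 °C to rt; aqueous NH4Cl
Reagents that add atoms: none
Why: Copper-hydride conjugate reduction with a silane as terminal reductant, in which the doubly ester-activated C1=C2 bond is the hydride acceptor (1,6-addition at the fully substituted C4 is blocked), hydride should enter at the less hindered C2 anti to the pseudoaxial side chain on C6 and the ester enolate is protonated at C1 by t-BuOH from the same open face, which sets C1 and C2 and gives the all-cis H1/H2/H6 array.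

Step 11
Reactants: 16 1-tert-butyl 2,5-dimethyl (1S,2R,5S,6R)-4-hexadecyl-6-[(2-hexadecyl-1,3-dioxolan-2-yl)methyl]cyclohex-3-ene-1,2,5-tricarboxylate
Product: 17 (1S,2R,5S,6R)-4-hexadecyl-2,5-bis(methoxycarbonyl)-6-(2-oxooctadecyl)cyclohex-3-ene-1-carboxylic acid
Conditions: CF3CO2H/CH2Cl2 (1:3), H2O (5 equiv), 0 °C to rt
Reagents that add atoms: water, O
Why: Acidolysis, in which the tert-butyl ester is cleaved through the tert-butyl cation and the dioxolane is hydrolysed by the wet acid in the same pot, while the methyl esters, the β,γ-alkene and the α-stereocentres (not enolised in acid) are left alone.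

Step 12
Reactants: 17 (1S,2R,5S,6R)-4-hexadecyl-2,5-bis(methoxycarbonyl)-6-(2-oxooctadecyl)cyclohex-3-ene-1-carboxylic acid
Product: 19 dimethyl (1S,4R,5S,6R)-2-hexadecyl-5-(3-methoxy-3-oxopropanoyl)-6-(2-oxooctadecyl)cyclohex-2-ene-1,4-dicarboxylate, via acyl imidazolide 18 (not isolated)
Conditions: 1,1′-carbonyldiimidazole, THF, rt; then KO2CCH2CO2Me, MgCl2, Et3N (premixed in MeCN), rt; 1 M HCl
Reagents that add atoms: potassium methyl malonate, COC(=O)CC(=O)[O-].[K+]
Why: Masamune–Brooks chain extension, in which the acyl imidazolide C-acylates the magnesium enolate of the malonate half ester and the acyl malonate loses CO2 on acidic work-up to give the β-keto ester (C5, C6 and the third CO2Me) under near-neutral conditions that should not epimerise the ring carbons next to the carbonyl groups.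

Step 13
Reactants: 19 dimethyl (1S,4R,5S,6R)-2-hexadecyl-5-(3-methoxy-3-oxopropanoyl)-6-(2-oxooctadecyl)cyclohex-2-ene-1,4-dicarboxylate
Product: 20 trimethyl (1S,4R,4aS,8aR)-2,7-dihexadecyl-5-oxo-1,4,4a,5,8,8a-hexahydronaphthalene-1,4,6-tricarboxylate
Conditions: piperidine (20 mol%), AcOH (20 mol%), toluene, 4 Å MS, 60 °C
Reagents that add atoms: none
Why: Intramolecular Knoevenagel condensation, in which the β-keto ester methylene (C6) adds to the C7 ketone in a 6-exo-trig aldol step and dehydration into conjugation closes ring B, the cis ring fusion being inherited from the cis side chains of 19 and piperidinium acetate being too weak a base to enolise C1, C4 or C4a.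

**Compound list**
1 | methyl acetoacetate | CC(=O)CC(=O)OC | starting material
2 | 1-bromopentadecane | CCCCCCCCCCCCCCCBr | starting material
3 | sodium lithium dianion (bis-enolate) of methyl acetoacetate | C=C([O-])C=C([O-])OC.[Na+].[Li+] | intermediate (not isolated)
4 | methyl 3-oxononadecanoate | CCCCCCCCCCCCCCCCC(=O)CC(=O)OC | intermediate
5 | methyl 2-(2-hexadecyl-1,3-dioxolan-2-yl)acetate | CCCCCCCCCCCCCCCCC1(CC(=O)OC)OCCO1 | intermediate
6 | 2-(2-hexadecyl-1,3-dioxolan-2-yl)acetaldehyde | CCCCCCCCCCCCCCCCC1(CC=O)OCCO1 | intermediate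
7 | methyl (2Z)-2-[2-(2-hexadecyl-1,3-dioxolan-2-yl)ethylidene]-3-oxononadecanoate | CCCCCCCCCCCCCCCCC(=O)/C(C(=O)OC)=C/CC1(CCCCCCCCCCCCCCCC)OCCO1 | intermediate
8 | methyl pyruvate | CC(=O)C(=O)OC | starting material
9 | tert-butyl (triphenyl-λ5-phosphanylidene)acetate | CC(C)(C)OC(=O)C=P(c1ccccc1)(c1ccccc1)c1ccccc1 | starting material
10 | 4-tert-butyl 1-methyl (2E)-2-methylbut-2-enedioate | COC(=O)/C(C)=C/C(=O)OC(C)(C)C | intermediate
11 | 4-tert-butyl 1-methyl (2Z)-2-(bromomethyl)but-2-enedioate (ester groups trans) | COC(=O)/C(CBr)=C/C(=O)OC(C)(C)C | intermediate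
12 | [(2Z)-4-tert-butoxy-2-(methoxycarbonyl)-4-oxobut-2-en-1-yl]triphenylphosphonium bromide | COC(=O)/C(C[P+](c1ccccc1)(c1ccccc1)c1ccccc1)=C/C(=O)OC(C)(C)C.[Br-] | intermediate
13 | 4-tert-butyl 1-methyl 2-[(triphenyl-λ5-phosphanylidene)methyl]but-2-enedioate (allylic ylide, C=C geometry labile and left open) | COC(=O)C(C=P(c1ccccc1)(c1ccccc1)c1ccccc1)=CC(=O)OC(C)(C)C | intermediate
14 | Michael-adduct ylide: 4-tert-butyl 1-methyl 3-[(2S)-1-(2-hexadecyl-1,3-dioxolan-2-yl)-3-(methoxycarbonyl)-4-oxoicosan-2-yl]-2-[(triphenyl-λ5-phosphanylidene)methyl]but-2-enedioate (keto ester carbon epimerising) | CCCCCCCCCCCCCCCCC(=O)C(C(=O)OC)[C@H](CC1(CCCCCCCCCCCCCCCC)OCCO1)C(C(=O)OC(C)(C)C)=C(C(=O)OC)C=P(c1ccccc1)(c1ccccc1)c1ccccc1 | intermediate (not isolated)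
15 | 1-tert-butyl 2,5-dimethyl (5S,6S)-4-hexadecyl-6-[(2-hexadecyl-1,3-dioxolan-2-yl)methyl]cyclohexa-1,3-diene-1,2,5-tricarboxylate | CCCCCCCCCCCCCCCCC1=CC(C(=O)OC)=C(C(=O)OC(C)(C)C)[C@@H](CC2(CCCCCCCCCCCCCCCC)OCCO2)[C@@H]1C(=O)OC | intermediate
16 | 1-tert-butyl 2,5-dimethyl (1S,2R,5S,6R)-4-hexadecyl-6-[(2-hexadecyl-1,3-dioxolan-2-yl)methyl]cyclohex-3-ene-1,2,5-tricarboxylate | CCCCCCCCCCCCCCCCC1=C[C@@H](C(=O)OC)[C@@H](C(=O)OC(C)(C)C)[C@@H](CC2(CCCCCCCCCCCCCCCC)OCCO2)[C@@H]1C(=O)OC | intermediate
17 | (1S,2R,5S,6R)-4-hexadecyl-2,5-bis(methoxycarbonyl)-6-(2-oxooctadecyl)cyclohex-3-ene-1-carboxylic acid | CCCCCCCCCCCCCCCCC1=C[C@@H](C(=O)OC)[C@@H](C(=O)O)[C@@H](CC(=O)CCCCCCCCCCCCCCCC)[C@@H]1C(=O)OC | intermediate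
18 | acyl imidazolide of 17: dimethyl (1S,4R,5S,6R)-2-hexadecyl-5-(imidazol-1-ylcarbonyl)-6-(2-oxooctadecyl)cyclohex-2-ene-1,4-dicarboxylate | CCCCCCCCCCCCCCCCC1=C[C@@H](C(=O)OC)[C@@H](C(=O)n2ccnc2)[C@@H](CC(=O)CCCCCCCCCCCCCCCC)[C@@H]1C(=O)OC | intermediate (not isolated)
19 | dimethyl (1S,4R,5S,6R)-2-hexadecyl-5-(3-methoxy-3-oxopropanoyl)-6-(2-oxooctadecyl)cyclohex-2-ene-1,4-dicarboxylate | CCCCCCCCCCCCCCCCC1=C[C@@H](C(=O)OC)[C@@H](C(=O)CC(=O)OC)[C@@H](CC(=O)CCCCCCCCCCCCCCCC)[C@@H]1C(=O)OC | intermediate
20 | trimethyl (1S,4R,4aS,8aR)-2,7-dihexadecyl-5-oxo-1,4,4a,5,8,8a-hexahydronaphthalene-1,4,6-tricarboxylate | CCCCCCCCCCCCCCCCC1=C[C@@H](C(=O)OC)[C@H]2C(=O)C(C(=O)OC)=C(CCCCCCCCCCCCCCCC)C[C@H]2[C@@H]1C(=O)OC | target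

**Step count**
Total: 13 steps. Longest linear sequence: 9 steps (steps 1, 2, 3, 4, 9, 10, 11, 12, 13).

**Steps most likely to fail**

Step 9. Uncatalysed addition of the ylide, or equilibration of the alkene geometry of 7, could erode the enantiomeric purity, and olefination of the hindered ketone by the stabilised ylide could be sluggish. The fallback uses known chemistry, sets out from 7 and comes back at 15. A quinine-derived bifunctional squaramide catalyses the enantioselective Michael addition of commercial tert-butyl acetoacetate (CC(=O)CC(=O)OC(C)(C)C) to 7. This gives the acyclic Michael adduct 1-tert-butyl 5-methyl (3R)-2-acetyl-4-heptadecanoyl-3-[(2-hexadecyl-1,3-dioxolan-2-yl)methyl]pentanedioate F1. Pyrrolidinium acetate then closes it by Hagemann-type aldol condensation of the acetyl methyl group onto the long-chain ketone, giving the cyclohexenone 1-tert-butyl 3-methyl (2S,3S)-4-hexadecyl-2-[(2-hexadecyl-1,3-dioxolan-2-yl)methyl]-6-oxocyclohex-4-ene-1,3-dicarboxylate F2. NaH and PhNTf2 convert its β-keto ester into the enol triflate 1-tert-butyl 5-methyl (5S,6S)-4-hexadecyl-6-[(2-hexadecyl-1,3-dioxolan-2-yl)methyl]-2-{[(trifluoromethyl)sulfonyl]oxy}cyclohexa-1,3-diene-1,5-dicarboxylate F3. Methoxycarbonylation (Pd(OAc)2, 1,3-bis(diphenylphosphino)propane, CO, MeOH, Et3N, DMF, 60 °C) then gives 15.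

Step 10. Hydride transfer to the tetrasubstituted alkene may be too slow, γ-protonation of an extended enolate may move the remaining double bond, or the facial selectivity may be poor. The fallback sets out from 15 and comes back at 17. Wet CF3CO2H in CH2Cl2 removes the tert-butyl ester and the ketal first, giving the diene acid (5S,6S)-4-hexadecyl-2,5-bis(methoxycarbonyl)-6-(2-oxooctadecyl)cyclohexa-1,3-diene-1-carboxylic acid F4. Carboxylate-directed hydrogenation with Ru(OAc)2[(S)-H8-BINAP] (or its antipode, whichever matches the facial bias of the substrate), H2 (50 bar), MeOH, 50 °C should then add H2 syn to the α,β-unsaturated acid only, because only that alkene can form the five-membered ruthenium carboxylate chelate, and so give 17.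

Step 4. β-Elimination of a dioxolane oxygen from the aldehyde enamine, self-condensation of 6, or Michael addition of a second molecule of 4 to the product could consume the material. The fallback sets out from 5 and comes back at 7 without an aldehyde. LiAlH4 reduces 5 to 2-(2-hexadecyl-1,3-dioxolan-2-yl)ethan-1-ol F5. CBr4/PPh3 (Appel reaction) gives 2-(2-bromoethyl)-2-hexadecyl-1,3-dioxolane F6. Keto ester 4 is C-alkylated with it (K2CO3, DMF, 60 °C) to racemic methyl 2-[2-(2-hexadecyl-1,3-dioxolan-2-yl)ethyl]-3-oxononadecanoate F7. NaH followed by N-bromosuccinimide gives racemic methyl 2-bromo-2-[2-(2-hexadecyl-1,3-dioxolan-2-yl)ethyl]-3-oxononadecanoate F8. Et3N in CH2Cl2 eliminates HBr toward the only β-hydrogens to give 7.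

**Further compounds**
F1 | step 9 | 1-tert-butyl 5-methyl (3R)-2-acetyl-4-heptadecanoyl-3-[(2-hexadecyl-1,3-dioxolan-2-yl)methyl]pentanedioate | CCCCCCCCCCCCCCCCC(=O)C(C(=O)OC)[C@H](CC1(CCCCCCCCCCCCCCCC)OCCO1)C(C(C)=O)C(=O)OC(C)(C)C
F2 | step 9 | 1-tert-butyl 3-methyl (2S,3S)-4-hexadecyl-2-[(2-hexadecyl-1,3-dioxolan-2-yl)methyl]-6-oxocyclohex-4-ene-1,3-dicarboxylate | CCCCCCCCCCCCCCCCC1=CC(=O)C(C(=O)OC(C)(C)C)[C@@H](CC2(CCCCCCCCCCCCCCCC)OCCO2)[C@@H]1C(=O)OC
F3 | step 9 | 1-tert-butyl 5-methyl (5S,6S)-4-hexadecyl-6-[(2-hexadecyl-1,3-dioxolan-2-yl)methyl]-2-{[(trifluoromethyl)sulfonyl]oxy}cyclohexa-1,3-diene-1,5-dicarboxylate | CCCCCCCCCCCCCCCCC1=CC(OS(=O)(=O)C(F)(F)F)=C(C(=O)OC(C)(C)C)[C@@H](CC2(CCCCCCCCCCCCCCCC)OCCO2)[C@@H]1C(=O)OC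
F4 | step 10 | (5S,6S)-4-hexadecyl-2,5-bis(methoxycarbonyl)-6-(2-oxooctadecyl)cyclohexa-1,3-diene-1-carboxylic acid | CCCCCCCCCCCCCCCCC1=CC(C(=O)OC)=C(C(=O)O)[C@@H](CC(=O)CCCCCCCCCCCCCCCC)[C@@H]1C(=O)OC
F5 | step 4 | 2-(2-hexadecyl-1,3-dioxolan-2-yl)ethan-1-ol | CCCCCCCCCCCCCCCCC1(CCO)OCCO1
F6 | step 4 | 2-(2-bromoethyl)-2-hexadecyl-1,3-dioxolane | CCCCCCCCCCCCCCCCC1(CCBr)OCCO1
F7 | step 4 | methyl 2-[2-(2-hexadecyl-1,3-dioxolan-2-yl)ethyl]-3-oxononadecanoate (racemic) | CCCCCCCCCCCCCCCCC(=O)C(CCC1(CCCCCCCCCCCCCCCC)OCCO1)C(=O)OC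
F8 | step 4 | methyl 2-bromo-2-[2-(2-hexadecyl-1,3-dioxolan-2-yl)ethyl]-3-oxononadecanoate (racemic) | CCCCCCCCCCCCCCCCC(=O)C(Br)(CCC1(CCCCCCCCCCCCCCCC)OCCO1)C(=O)OC
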